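**Plan**
Retrosynthesis: the sulfate ester and the two benzyl ethers are removed first. Ring A is then cut at C3a–C7a and C4–C5, which also opens the dihydrofuran ring.
Enabling feature: ring A (C3a, C4, C5, C6, C7, C7a) carries O1 on C7a and OMe on the adjacent C7, and is fused through C7a–O1 and C3a–C3. C7a–C7–C6–C5 can therefore come from the carbon diene of a 3-alkoxy-4-methoxy-6-alkylpyridazine, and C3a–C4 from a terminal alkyne at the end of the O1–C2–C3 chain.
Further cuts: O1–C7a (SNAr), C2–C3 (allenylzinc addition to O-benzylvanillin) and C5–side chain (Negishi coupling).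
Forward: a pyridazine fragment (2 steps) and an alkynol fragment (4 steps) are joined through O1. Heating then forms ring A and the dihydrofuran ring together with loss of N2, and desilylation, sulfation and hydrogenolysis finish the route.
Stereochemistry: a lipase resolution provides an (S)-propargylic alcohol. Its mesylate transfers chirality to C3 through an axially chiral allenylzinc, whose closed transition state sets C2 anti. Neither centre is touched afterwards, so anti becomes 2,3-trans (2S,3R).

Key step: step 8

Assumption: the target is drawn as the free hydrogen sulfate, so the sulfate is carried as its sodium salt and protonated only at the very end.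

**Step 1**
Reactants: 1 3,4,6-trichloropyridazine
Product: 2 3,6-dichloro-4-methoxypyridazine
Conditions: NaOMe (1.0 equiv), MeOH, 0 °C → rt
Reagents that add atoms: sodium methoxide, [Na+].[O-]C
Why: SNAr: C4 of the trichloride, para to N1 and next to the C3 chlorine, is the position methoxide attacks first, and one equivalent at low temperature stops at monosubstitution.

**Step 2**
Reactants: 2 3,6-dichloro-4-methoxypyridazine; 3 (3-bromopropoxy)(tert-butyl)dimethylsilane
Product: 5 3-chloro-4-methoxy-6-[3-(tert-butyldimethylsilyloxy)propyl]pyridazine, via alkylzinc bromide 4 (not isolated)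
Conditions: 3, Zn dust, I2 (5 mol %), DMA, 80 °C; then 2, PdCl2(dppf) (3 mol %), THF, 50 °C
Reagents that add atoms: zinc, [Zn] (kept in 4 only, lost again on the way to 5)
Why: Negishi coupling: zerovalent palladium should insert into C6–Cl, the bond that is neither crowded nor enriched by π-donation from the ortho methoxy group (checkable by NOE from H5 to both OMe and the new CH2), the alkylated product is too electron-rich to couple twice, and the chain is carried as a silyl ether so that no ester meets the alkoxide of step 7.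

**Step 3**
Reactants: 6 benzyloxyacetaldehyde; 7 ethynylmagnesium bromide
Product: 8 rac-1-(benzyloxy)but-3-yn-2-ol
Conditions: THF, −78 → 0 °C
Reagents that add atoms: none
Why: Grignard 1,2-addition of an acetylide to an unhindered aldehyde; the new carbinol centre forms racemic and is resolved in step 4.

**Step 4**
Reactants: 8 rac-1-(benzyloxy)but-3-yn-2-ol
Product: 9 (S)-1-(benzyloxy)but-3-yn-2-ol
Conditions: Burkholderia cepacia lipase (Amano PS), vinyl acetate, MTBE, 30 °C, stopped just past half conversion; chromatography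
Reagents that add atoms: none
Why: Lipase-catalysed kinetic resolution by irreversible transesterification: by the usual size rule for secondary alcohols the enzyme acetylates the enantiomer with the large CH2OBn and the small ethynyl group in the (R) arrangement, so the (S)-alcohol is left behind and its enantiopurity rises as conversion passes one half.

**Step 5**
Reactants: 9 (S)-1-(benzyloxy)but-3-yn-2-ol
Product: 10 (S)-1-(benzyloxy)but-3-yn-2-yl methanesulfonate
Conditions: MsCl, Et3N, CH2Cl2, −78 → 0 °C
Reagents that add atoms: methanesulfonyl chloride, CS(=O)(=O)Cl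
Why: O-Sulfonylation breaks no bond at the stereocentre, so the (S) configuration is kept; the mesylate is used without delay.

**Step 6**
Reactants: 10 (S)-1-(benzyloxy)but-3-yn-2-yl methanesulfonate; 11 4-(benzyloxy)-3-methoxybenzaldehyde (O-benzylvanillin)
Product: 13 (1S,2R)-1-[4-(benzyloxy)-3-methoxyphenyl]-2-[(benzyloxy)methyl]but-3-yn-1-ol, via allenylzinc mesylate 12 (not isolated)
Conditions: Pd(OAc)2 (5 mol %), PPh3 (5 mol %), Et2Zn (2.5 equiv), THF, −78 → −20 °C
Reagents that add atoms: diethylzinc, CC[Zn]CC (zinc kept in 12 only)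
Why: Marshall propargylation: zerovalent palladium displaces the mesylate anti (SN2′), Et2Zn converts the allenylpalladium into the (P)-allenylzinc 12, and 12 adds to the aldehyde through a closed SE2′ transition state on the face that carries zinc, so the propargylic centre (C3 of the target) becomes R by chirality transfer with net inversion of the mesylate carbon, and the carbinol centre (C2 of the target) becomes S because the aryl group turns away from CH2OBn (anti adduct); any syn isomer is removed by chromatography.

**Step 7**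
Reactants: 13 (1S,2R)-1-[4-(benzyloxy)-3-methoxyphenyl]-2-[(benzyloxy)methyl]but-3-yn-1-ol; 5 3-chloro-4-methoxy-6-[3-(tert-butyldimethylsilyloxy)propyl]pyridazine
Product: 15 3-{(1S,2R)-1-[4-(benzyloxy)-3-methoxyphenyl]-2-[(benzyloxy)methyl]but-3-ynyloxy}-4-methoxy-6-[3-(tert-butyldimethylsilyloxy)propyl]pyridazine, via sodium alkoxide 14 (not isolated)
Conditions: NaH (1.05 equiv), THF, 0 °C; then 5, THF/DMF, 0 → 50 °C
Reagents that add atoms: sodium hydride, [Na+].[H-] (sodium kept in 14 only)
Why: SNAr (addition–elimination) at the only remaining C–Cl bond, activated by the adjacent N2; only the O–H bond of 13 is broken, so both stereocentres are kept, and one equivalent of base in a weakly polar medium avoids alkyne–allene isomerisation.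

**Step 8**
Reactants: 15 3-{(1S,2R)-1-[4-(benzyloxy)-3-methoxyphenyl]-2-[(benzyloxy)methyl]but-3-ynyloxy}-4-methoxy-6-[3-(tert-butyldimethylsilyloxy)propyl]pyridazine
Product: 17 (2S,3R)-2-[4-(benzyloxy)-3-methoxyphenyl]-3-[(benzyloxy)methyl]-5-[3-(tert-butyldimethylsilyloxy)propyl]-7-methoxy-2,3-dihydrobenzofuran, via diazabicyclooctatriene adduct 16 (not isolated)
Conditions: 1,3,5-triisopropylbenzene (0.01 M), BHT (10 mol %), argon, base-washed sealed tube, 210 °C
Reagents that add atoms: none
Why: The four ring carbons C3–C4–C5–C6 of the diazine act as the 4π partner and the tethered terminal alkyne as the 2π partner of an intramolecular inverse-electron-demand Diels–Alder reaction that gives the bridged azo compound 16, and 16 at once loses N2 by retro-[4+2] cleavage, which makes the sequence irreversible and leaves benzene ring A. The closest known reaction type is the thermal conversion of 3-(but-3-ynyloxy)pyridazines into 2,3-dihydrobenzofurans. The dihydrofuran ring closes as a five-membered ring when the internal alkyne carbon bonds to diazine C3 (bond C3a–C7a) across the three-atom O1–C2–C3 tether, and ring A closes as a six-membered ring by the cycloaddition itself when the alkyne CH bonds to diazine C6 (bond C4–C5). No lasting stereocentre is created: the two bridgeheads of 16 disappear on aromatisation, so attack on either face of the diazine leads to the same product, while C2 and C3 lie on the tether, lose no bond, and turn the anti arrangement of 15 into the 2,3-trans ring. The selectivity needed is regiochemical and is enforced by the short tether, which lets the internal alkyne carbon reach only C3, so that the CH ends up next to the carbon that bears the side chain. The two oxygen donors make the diazine a sluggish diene, which is why about 210 °C is planned; intramolecularity and the two tether substituents, which favour the folded rotamer, make up for this, and an apolar, acid-free, dilute medium holds back ionisation or retro-ene cleavage of the benzylic ether.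

**Step 9**
Reactants: 17 (2S,3R)-2-[4-(benzyloxy)-3-methoxyphenyl]-3-[(benzyloxy)methyl]-5-[3-(tert-butyldimethylsilyloxy)propyl]-7-methoxy-2,3-dihydrobenzofuran
Product: 18 3-{(2S,3R)-2-[4-(benzyloxy)-3-methoxyphenyl]-3-[(benzyloxy)methyl]-7-methoxy-2,3-dihydrobenzofuran-5-yl}propan-1-ol
Conditions: HF·pyridine, pyridine, THF, 0 °C → rt
Reagents that add atoms: none
Why: Fluoride-driven cleavage of the primary silyl ether (strong Si–F bond) under buffered conditions that leave the benzyl ethers, the aryl ethers and both stereocentres alone.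

**Step 10**
Reactants: 18 3-{(2S,3R)-2-[4-(benzyloxy)-3-methoxyphenyl]-3-[(benzyloxy)methyl]-7-methoxy-2,3-dihydrobenzofuran-5-yl}propan-1-ol
Product: 20 sodium 3-{(2S,3R)-2-[4-(benzyloxy)-3-methoxyphenyl]-3-[(benzyloxy)methyl]-7-methoxy-2,3-dihydrobenzofuran-5-yl}propyl sulfate, via pyridinium sulfate 19 (not isolated)
Conditions: SO3·pyridine (3 equiv), DMF, rt; then aq. NaHCO3
Reagents that add atoms: sulfur trioxide–pyridine complex, [O-]S(=O)(=O)[n+]1ccccc1; sodium hydrogen carbonate, [Na+].OC([O-])=O
Why: O-Sulfation of the only free hydroxyl group by the SO3–amine complex, followed by cation exchange to the stable sodium salt; the mild, slightly basic medium does not affect the benzylic C2–O1 bond.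

**Step 11**
Reactants: 20 sodium 3-{(2S,3R)-2-[4-(benzyloxy)-3-methoxyphenyl]-3-[(benzyloxy)methyl]-7-methoxy-2,3-dihydrobenzofuran-5-yl}propyl sulfate
Product: 22 3-[(2S,3R)-2-(4-hydroxy-3-methoxyphenyl)-3-(hydroxymethyl)-7-methoxy-2,3-dihydrobenzofuran-5-yl]propyl hydrogen sulfate (CNP0220090.1), via sodium salt 21 (not isolated)
Conditions: H2 (1 atm), 10% Pd/C, MeOH, rt; filter; HCl (1.0 equiv), H2O, 0 °C; C18 desalting, cold lyophilisation
Reagents that add atoms: none
Why: Hydrogenolysis: both benzyl ethers are cleaved over Pd/C at one atmosphere of H2 while the primary alkyl sulfate salt is inert and the hindered ring C2–O1 bond reacts much more slowly, so the reaction is stopped at full debenzylation, and one equivalent of cold HCl then converts the sodium salt 21 into the free hydrogen sulfate without touching C2 or C3.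

**Compound list**
1 | 3,4,6-trichloropyridazine | Clc1cc(Cl)c(Cl)nn1 | starting material
2 | 3,6-dichloro-4-methoxypyridazine | COc1cc(Cl)nnc1Cl | intermediate
3 | (3-bromopropoxy)(tert-butyl)dimethylsilane | BrCCCO[Si](C)(C)C(C)(C)C | starting material
4 | [3-(tert-butyldimethylsilyloxy)propyl]zinc bromide | Br[Zn]CCCO[Si](C)(C)C(C)(C)C | intermediate
5 | 3-chloro-4-methoxy-6-[3-(tert-butyldimethylsilyloxy)propyl]pyridazine | COc1cc(CCCO[Si](C)(C)C(C)(C)C)nnc1Cl | intermediate
6 | benzyloxyacetaldehyde | O=CCOCc1ccccc1 | starting material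
7 | ethynylmagnesium bromide | C#C[Mg]Br | starting material
8 | rac-1-(benzyloxy)but-3-yn-2-ol | C#CC(O)COCc1ccccc1 | intermediate
9 | (S)-1-(benzyloxy)but-3-yn-2-ol | C#C[C@H](O)COCc1ccccc1 | intermediate
10 | (S)-1-(benzyloxy)but-3-yn-2-yl methanesulfonate | C#C[C@H](OS(C)(=O)=O)COCc1ccccc1 | intermediate
11 | 4-(benzyloxy)-3-methoxybenzaldehyde | COc1cc(C=O)ccc1OCc1ccccc1 | starting material
12 | (P)-[4-(benzyloxy)buta-1,2-dien-1-yl]zinc methanesulfonate | [H]C([Zn]OS(C)(=O)=O)=[C@]=C([H])COCc1ccccc1 | intermediate
13 | (1S,2R)-1-[4-(benzyloxy)-3-methoxyphenyl]-2-[(benzyloxy)methyl]but-3-yn-1-ol (anti) | COc1cc([C@@H](O)[C@@H](COCc2ccccc2)C#C)ccc1OCc1ccccc1 | intermediate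
14 | sodium alkoxide of 13 | COc1cc([C@@H]([O-])[C@@H](COCc2ccccc2)C#C)ccc1OCc1ccccc1.[Na+] | intermediate
15 | 3-{(1S,2R)-1-[4-(benzyloxy)-3-methoxyphenyl]-2-[(benzyloxy)methyl]but-3-ynyloxy}-4-methoxy-6-[3-(tert-butyldimethylsilyloxy)propyl]pyridazine | COc1cc([C@@H](Oc2nnc(CCCO[Si](C)(C)C(C)(C)C)cc2OC)[C@@H](COCc2ccccc2)C#C)ccc1OCc1ccccc1 | intermediate
16 | tetrahydrofuran-fused 2,3-diazabicyclo[2.2.2]octa-2,5,7-triene adduct of 15 (either bridgehead diastereomer; tether centres as in 15) | COC1=CC2(CCCO[Si](C)(C)C(C)(C)C)N=NC13O[C@H](c4ccc(OCc5ccccc5)c(OC)c4)[C@@H](COCc4ccccc4)C3=C2 | intermediate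
17 | (2S,3R)-2-[4-(benzyloxy)-3-methoxyphenyl]-3-[(benzyloxy)methyl]-5-[3-(tert-butyldimethylsilyloxy)propyl]-7-methoxy-2,3-dihydrobenzofuran (trans) | COc1cc([C@H]2Oc3c(OC)cc(CCCO[Si](C)(C)C(C)(C)C)cc3[C@@H]2COCc2ccccc2)ccc1OCc1ccccc1 | intermediate
18 | 3-{(2S,3R)-2-[4-(benzyloxy)-3-methoxyphenyl]-3-[(benzyloxy)methyl]-7-methoxy-2,3-dihydrobenzofuran-5-yl}propan-1-ol | COc1cc([C@H]2Oc3c(OC)cc(CCCO)cc3[C@@H]2COCc2ccccc2)ccc1OCc1ccccc1 | intermediate
19 | pyridinium salt of the propyl sulfate of 18 | COc1cc([C@H]2Oc3c(OC)cc(CCCOS(=O)(=O)[O-])cc3[C@@H]2COCc2ccccc2)ccc1OCc1ccccc1.c1cc[nH+]cc1 | intermediate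
20 | sodium salt of the propyl sulfate of 18 | COc1cc([C@H]2Oc3c(OC)cc(CCCOS(=O)(=O)[O-])cc3[C@@H]2COCc2ccccc2)ccc1OCc1ccccc1.[Na+] | intermediate
21 | sodium 3-[(2S,3R)-2-(4-hydroxy-3-methoxyphenyl)-3-(hydroxymethyl)-7-methoxy-2,3-dihydrobenzofuran-5-yl]propyl sulfate | COc1cc([C@H]2Oc3c(OC)cc(CCCOS(=O)(=O)[O-])cc3[C@@H]2CO)ccc1O.[Na+] | intermediate
22 | 3-[(2S,3R)-2-(4-hydroxy-3-methoxyphenyl)-3-(hydroxymethyl)-7-methoxy-2,3-dihydrobenzofuran-5-yl]propyl hydrogen sulfate | COc1cc([C@H]2Oc3c(OC)cc(CCCOS(=O)(=O)O)cc3[C@@H]2CO)ccc1O | target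

Total step count: 11
Longest linear sequence: 9 steps (steps 3–11, from 6 to 22)

**Steps most likely to fail**

**Step 8.** Two oxygen donors and an alkyl group leave the diazine a reluctant diene. The cycloaddition may therefore be outrun by thermal decay of the secondary benzylic diazinyl ether, through ionisation with O-to-N shift or epimerisation at C2, or through retro-ene loss of the pyridazinone.

Fallback: carry chlorine instead of the alkyl chain on the diazine through the cycloaddition and attach the chain afterwards. It sets out from 13 (as its alkoxide 14) and 2. The alkoxide is added to dichloride 2 in THF at 0 °C. Small alkoxides favour C3 next to the methoxy group, and any C6 isomer is separated, to give the 6-chloropyridazinyl ether F1. Heating F1 in 1,3,5-triisopropylbenzene places the σ-acceptor chlorine on the diene terminus, as in the classical examples of this reaction. The reaction passes through the chloro adduct F2 to the 5-chloro-2,3-dihydrobenzofuran F3. A Negishi coupling of F3 with 4 (Pd(OAc)2, SPhos, THF, 60 °C) comes back to the route at 17.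

**Step 6.** The allenylzinc may lose benzyloxide by 1,4-elimination before it meets the aldehyde, and the allenylpalladium may racemise. The facial discrimination that gives the anti isomer is also weaker with aromatic aldehydes.

Fallback: build the same two centres by an auxiliary-controlled aldol reaction and make the alkyne afterwards. It sets out from 11.
- (S)-4-Benzyloxazolidin-2-one is acylated with (E)-but-2-enoyl chloride (n-BuLi, THF, −78 °C) to the crotonyl imide F4.
- The boron dienolate of F4 (Bu2BOTf, Et3N, CH2Cl2, −78 °C) reacts with 11 at its α-carbon in an Evans syn aldol reaction to give the (2S,3S) α-vinyl aldol F5.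
- TBSOTf/2,6-lutidine gives the silyl ether F6.
- LiBH4 removes the auxiliary and gives the primary alcohol F7.
- 2-Benzyloxy-1-methylpyridinium triflate with MgO in PhCF3 (neutral, so no silyl shift) gives the benzyl ether F8.
- Lemieux–Johnson cleavage of the vinyl group (OsO4 cat., NaIO4, 2,6-lutidine, dioxane/H2O) gives the aldehyde F9.
- Ohira–Bestmann homologation (dimethyl (1-diazo-2-oxopropyl)phosphonate, K2CO3, MeOH, 0 °C) gives the silylated alkynol F10.
- TBAF in THF comes back to the route at 13.

The former acyl carbon becomes CH2OBn and the vinyl group becomes the alkyne, so the syn aldol corresponds to the anti arrangement of 13.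

**Step 7.** Substitution at the electron-rich, hindered C3 may be slow, which gives time for exchange of the C4 methoxy group. It also gives time for base-induced alkyne–allene isomerisation, which would scramble the propargylic centre.

Fallback: form the C–O bond by ipso-substitution of a sulfone instead of a chloride. It sets out from 5. NaSMe (THF, rt) gives the methyl sulfide F11, and mCPBA (2 equiv, NaHCO3, CH2Cl2, 0 °C) gives the methyl sulfone F12. Alkoxide 14 displaces methanesulfinate from F12 at −20 to 0 °C, which comes back to the route at 15.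

**Further compounds**
F1 | step 8 | 3-{(1S,2R)-1-[4-(benzyloxy)-3-methoxyphenyl]-2-[(benzyloxy)methyl]but-3-ynyloxy}-6-chloro-4-methoxypyridazine | COc1cc([C@@H](Oc2nnc(Cl)cc2OC)[C@@H](COCc2ccccc2)C#C)ccc1OCc1ccccc1
F2 | step 8 | chloro-substituted 2,3-diazabicyclo[2.2.2]octa-2,5,7-triene adduct of F1 (either bridgehead diastereomer) | COC1=CC2(Cl)N=NC13O[C@H](c4ccc(OCc5ccccc5)c(OC)c4)[C@@H](COCc4ccccc4)C3=C2
F3 | step 8 | (2S,3R)-2-[4-(benzyloxy)-3-methoxyphenyl]-3-[(benzyloxy)methyl]-5-chloro-7-methoxy-2,3-dihydrobenzofuran | COc1cc([C@H]2Oc3c(OC)cc(Cl)cc3[C@@H]2COCc2ccccc2)ccc1OCc1ccccc1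
F4 | step 6 | (S)-4-benzyl-3-[(E)-but-2-enoyl]oxazolidin-2-one | C/C=C/C(=O)N1[C@@H](Cc2ccccc2)COC1=O
F5 | step 6 | (S)-4-benzyl-3-{(2S,3S)-3-[4-(benzyloxy)-3-methoxyphenyl]-2-ethenyl-3-hydroxypropanoyl}oxazolidin-2-one | COc1cc([C@@H](O)[C@@H](C(=O)N2[C@@H](Cc3ccccc3)COC2=O)C=C)ccc1OCc1ccccc1
F6 | step 6 | tert-butyldimethylsilyl ether of F5 (2S,3S) | COc1cc([C@@H](O[Si](C)(C)C(C)(C)C)[C@@H](C(=O)N2[C@@H](Cc3ccccc3)COC2=O)C=C)ccc1OCc1ccccc1
F7 | step 6 | (2R)-2-{(S)-[4-(benzyloxy)-3-methoxyphenyl](tert-butyldimethylsilyloxy)methyl}but-3-en-1-ol | COc1cc([C@@H](O[Si](C)(C)C(C)(C)C)[C@@H](CO)C=C)ccc1OCc1ccccc1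
F8 | step 6 | benzyl ether of F7 | COc1cc([C@@H](O[Si](C)(C)C(C)(C)C)[C@@H](COCc2ccccc2)C=C)ccc1OCc1ccccc1
F9 | step 6 | (2R,3S)-3-[4-(benzyloxy)-3-methoxyphenyl]-2-[(benzyloxy)methyl]-3-(tert-butyldimethylsilyloxy)propanal | COc1cc([C@@H](O[Si](C)(C)C(C)(C)C)[C@@H](COCc2ccccc2)C=O)ccc1OCc1ccccc1
F10 | step 6 | tert-butyldimethylsilyl ether of 13 (1S,2R) | COc1cc([C@@H](O[Si](C)(C)C(C)(C)C)[C@@H](COCc2ccccc2)C#C)ccc1OCc1ccccc1
F11 | step 7 | 4-methoxy-3-(methylsulfanyl)-6-[3-(tert-butyldimethylsilyloxy)propyl]pyridazine | COc1cc(CCCO[Si](C)(C)C(C)(C)C)nnc1SC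
F12 | step 7 | 4-methoxy-3-(methylsulfonyl)-6-[3-(tert-butyldimethylsilyloxy)propyl]pyridazine | COc1cc(CCCO[Si](C)(C)C(C)(C)C)nnc1S(C)(=O)=O
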